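Leave cedar and elm closed at 100 °C for the full 25 d, and add nothing. Each holds substrate, reagent and precatalyst, and little product should show in the first days: Tuesday's, at 95 °C, had 2.5% at 3.00 d.

| setting | Tuesday's | Friday's | Monday's | cedar | elm |
|---|---|---|---|---|---|
| substrate | 48 mM | 48 mM | 59 mM | 100 mM | 48 mM |
| reagent | 15 mM | 17 mM | 28.8 mM | 20.0 mM | 28.8 mM |
| precatalyst | 0.53 mM | 0.53 mM | 0.53 mM | 0.53 mM | 0.53 mM |
| temperature | 95 °C | 106 °C | 95 °C | 100 °C | 100 °C |
| remark | run made earlier | run made earlier | run made earlier |  |  |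
| time |  |  |  | 25 d | 25 d |

| run | time / d | product / % | substrate / % |
|---|---|---|---|
| Tuesday's | 1.04 | 0.3 | 99.5 |
| Tuesday's | 3.00 | 2.5 | 97.0 |
| Tuesday's | 6.00 | 10.2 | 90.1 |
| Tuesday's | 8.00 | 15.2 | 84.1 |
| Tuesday's | 12.0 | 25.4 | 74.3 |
| Friday's | 1.04 | 3.1 | 97.3 |
| Friday's | 2.08 | 10.1 | 89.4 |
| Friday's | 4.00 | 25.7 | 73.8 |
| Friday's | 6.00 | 33.7 | 65.4 |
| Friday's | 12.0 | 35.4 | 64.4 |
| Monday's | 1.04 | 0 | 99.6 |
| Monday's | 3.00 | 2.3 | 97.4 |
| Monday's | 6.00 | 9.4 | 89.7 |
| Monday's | 8.00 | 15.3 | 84.0 |
| Monday's | 12.0 | 28.8 | 71.0 |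

(readings scatter by 0.3 percentage points)

- the numbers in the tables scatter with a standard deviation of 0.3 percentage points

- the flask that ends with the higher amount of product, in percent of the substrate charged, or "neither" when 2 percentage points or less lies between them (cedar / elm / neither)
- final product, as a percentage of the substrate charged, in cedar
- final product, as a percentage of the substrate charged, in elm

We solve the end first. Friday's moved from 33.7% at 6.00 d to 35.4% at 12.0 d, and its reagent over substrate is 35.4%. So we read reagent as the limiting reagent, used one for one, and carry the ceiling Y: the reagent charged divided by the substrate charged, which is 60.0% in elm and 20.0% in cedar.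

Then the pace. Let r be the share of the charge turned into product per day. Late in Tuesday's r was 0.0255 /d, and in the middle of Friday's 0.0813 /d. Their geometric mean, 0.0455 /d, is our r for 100 °C. Monday's, with more substrate and more reagent, kept pace with Tuesday's in percent: 15.3% against 15.2% at 8.00 d.

At that pace, Y takes 4.39 d in cedar and 13.2 d in elm. That leaves elm 11.8 d for its slow start, longer than the 6.00 d that Tuesday's, at 95 °C, took to reach 10.2%. We expect both flasks at Y, with elm ahead by 40 points.

The forecast gives 20% for cedar and 58% for elm, which is less than our Y for elm, and names elm: “It should just reach the cap, unless the catalyst dies late, which these runs cannot exclude.”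

Cedar ends at 20.0% and elm at 60.0%, so elm leads, each at its Y of 20.0% and 60.0%, and the forecast for elm stood 2 points under. In cedar the midpoint of the turnover of the step from reagent and catalyst intermediate A to catalyst intermediate B came at 5.32 d, earlier than the 25 d allowed, and reagent stands at 0.470% of its charge at 12.5 d and 0% at 25.0 d.

    substrate + free catalyst ⇌ catalyst intermediate A (K = 50.0 /M, k = 8900 /M/h, Ea = 42.0 kJ/mol, ΔH = −14.0 kJ/mol)
    reagent + catalyst intermediate A ⇌ catalyst intermediate B (K = 64.0 /M, k = 130 /M/h, Ea = 82.0 kJ/mol, ΔH = −53.0 kJ/mol)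
    catalyst intermediate B ⇌ by-product + catalyst intermediate C (K = 0.320 M, k = 180 /h, Ea = 108 kJ/mol, ΔH = −31.0 kJ/mol)
    catalyst intermediate C ⇌ catalyst intermediate D (K = 0.210, k = 7.80 /h, Ea = 121 kJ/mol, ΔH = 1.00 kJ/mol)
    catalyst intermediate D → free catalyst + product (k = 4.10 /h, Ea = 116 kJ/mol)
    precatalyst ⇌ free catalyst (K = 21.0, k = 0.00670 /h, Ea = 130 kJ/mol, ΔH = −64.0 kJ/mol)
    (constants at 100 °C)

A repeat of cedar with 25 mM of substrate has Y = 80.0%. Computed, it ends at 79.8%, with 0.304% of its reagent left.

The runs were computed for substances that don't exist; the scatter is artificial.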